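**Retrosynthetic overview**
1. Lespeflorin C4 ⇐ benzylic-selective dehydrogenation of a (2S)-1-arylpropane-1,2-diol ⇐ reductive cleavage of its C2 O-carbamate.
2. Key C1–C2 disconnection: C2 is by nature the electrophilic carbonyl carbon of (4-methoxyphenyl)acetaldehyde. Here it is used as a configurationally defined α-carbamoyloxy organolithium (s-BuLi/(+)-sparteine deprotonation) and joined to the equally electrophilic aryl-aldehyde carbon C1. This one step makes the C–C bond and fixes C2 as S.
3. Aryl aldehyde ⇐ Stille prenylation ⇐ regioselective bromination of 4-hydroxy-2-methoxybenzaldehyde; carbamate ⇐ 2-(4-methoxyphenyl)ethanol.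
4. No ring is formed: both benzene rings are bought intact.

Assumption: the stereocentre is (S) as read from the SMILES, and (+)-sparteine is taken as a purchasable, recoverable ligand.

**Route**

Step 1
Reactants: 1 2-(4-methoxyphenyl)ethanol; 2 N,N-diisopropylcarbamoyl chloride
Product: 3 2-(4-methoxyphenyl)ethyl N,N-diisopropylcarbamate
Conditions: Et3N, CH2Cl2, reflux, 24 h
Reagents that add atoms: none
Why: Acyl substitution (O-carbamoylation) of the primary alcohol gives the hindered carbamate, which resists attack by alkyllithiums and directs lithiation to the adjacent O–CH2 group.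

Step 2
Reactants: 4 4-hydroxy-2-methoxybenzaldehyde
Product: 5 5-bromo-4-hydroxy-2-methoxybenzaldehyde
Conditions: NBS (1.05 equiv), MeCN, 0 °C → rt
Reagents that add atoms: N-bromosuccinimide, O=C1CCC(=O)N1Br
Why: Electrophilic aromatic bromination in which the hydroxy group (ortho) and the methoxy group (para) both direct to C5, while C3 between the two oxygens is sterically shielded.

Step 3
Reactants: 5 5-bromo-4-hydroxy-2-methoxybenzaldehyde; 6 tributyl(3-methylbut-2-en-1-yl)stannane
Product: 7 4-hydroxy-2-methoxy-5-(3-methylbut-2-en-1-yl)benzaldehyde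
Conditions: Pd(PPh3)4 (5 mol %), DMF, 100 °C
Reagents that add atoms: none
Why: Stille coupling in which zerovalent palladium inserts into the C–Br bond, the prenyl group is transferred from tin and reductive elimination at the unhindered primary allyl terminus gives the linear prenyl arene, under neutral conditions that tolerate the free phenol and do not allylate the aldehyde.

Step 4
Reactants: 3 2-(4-methoxyphenyl)ethyl N,N-diisopropylcarbamate; 7 4-hydroxy-2-methoxy-5-(3-methylbut-2-en-1-yl)benzaldehyde
Product: 11 (1RS,2S)-1-hydroxy-1-[4-hydroxy-2-methoxy-5-(3-methylbut-2-en-1-yl)phenyl]-3-(4-methoxyphenyl)propan-2-yl N,N-diisopropylcarbamate, via aryl trimethylsilyl ether 8 (not isolated), via lithiated carbamate 9 (not isolated), via silylated adduct 10 (not isolated)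
Conditions: 7, (Me3Si)2NH (0.6 equiv), Me3SiCl (cat.), PhMe, 60 °C, then evaporate (→ 8); separately 3 (1.4 equiv), s-BuLi (1.3 equiv), (+)-sparteine (1.4 equiv), Et2O, −78 °C, 5 h (→ 9); add 8, −78 °C, 2 h; NH4Cl (aq); K2CO3 (cat.), MeOH, 0 °C
Reagents that add atoms: none
Why: Hoppe asymmetric deprotonation, in which s-BuLi/(+)-sparteine removes the pro-R proton next to oxygen to give the configurationally stable (R)-α-carbamoyloxy organolithium 9 (an aldehyde-level carbon turned into a nucleophile), which adds to the transiently silylated aldehyde 8 with retention at carbon so that C2 is set as S (expected er about 95:5 or better), while C1 forms as a diastereomer mixture that is erased in step 6 and the labile aryl silyl ether is methanolysed on work-up.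

Step 5
Reactants: 11 (1RS,2S)-1-hydroxy-1-[4-hydroxy-2-methoxy-5-(3-methylbut-2-en-1-yl)phenyl]-3-(4-methoxyphenyl)propan-2-yl N,N-diisopropylcarbamate
Product: 12 (1RS,2S)-1-[4-hydroxy-2-methoxy-5-(3-methylbut-2-en-1-yl)phenyl]-3-(4-methoxyphenyl)propane-1,2-diol
Conditions: LiAlH4 (6 equiv), THF, 0 → 50 °C, 4 h; potassium sodium tartrate (KNaC4H4O6, aq) work-up
Reagents that add atoms: none
Why: Reductive decarbamoylation, in which hydride delivered from the neighbouring aluminium alkoxide attacks the carbamate carbonyl and breaks only the acyl C–O bond, so the C2–O bond and its S configuration are untouched, and keeping the temperature at or below 50 °C avoids hydrogenolysis of the para-hydroxybenzylic C1–O bond.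

Step 6
Reactants: 12 (1RS,2S)-1-[4-hydroxy-2-methoxy-5-(3-methylbut-2-en-1-yl)phenyl]-3-(4-methoxyphenyl)propane-1,2-diol
Product: 13 Lespeflorin C4, (2S)-2-hydroxy-1-[4-hydroxy-2-methoxy-5-(3-methylbut-2-en-1-yl)phenyl]-3-(4-methoxyphenyl)propan-1-one
Conditions: DDQ (1.05 equiv), NaHCO3, 1,4-dioxane, 10 °C → rt, 30 min
Reagents that add atoms: none
Why: DDQ dehydrogenation by hydride abstraction is fast only at the C1–H bond, which is conjugated to the para-hydroxy and ortho-methoxy groups and carries its own oxygen, so the homobenzylic C2 alcohol is left alone and, under these buffered non-basic conditions, the S stereocentre next to the new ketone does not enolise.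

**Compound list**
1 | 2-(4-methoxyphenyl)ethanol | COc1ccc(CCO)cc1 | starting material
2 | N,N-diisopropylcarbamoyl chloride | CC(C)N(C(C)C)C(=O)Cl | starting material
3 | 2-(4-methoxyphenyl)ethyl N,N-diisopropylcarbamate | COc1ccc(CCOC(=O)N(C(C)C)C(C)C)cc1 | intermediate
4 | 4-hydroxy-2-methoxybenzaldehyde | COc1cc(O)ccc1C=O | starting material
5 | 5-bromo-4-hydroxy-2-methoxybenzaldehyde | COc1cc(O)c(Br)cc1C=O | intermediate
6 | tributyl(3-methylbut-2-en-1-yl)stannane | CCCC[Sn](CCCC)(CCCC)CC=C(C)C | starting material
7 | 4-hydroxy-2-methoxy-5-(3-methylbut-2-en-1-yl)benzaldehyde | COc1cc(O)c(CC=C(C)C)cc1C=O | intermediate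
8 | 2-methoxy-5-(3-methylbut-2-en-1-yl)-4-(trimethylsilyloxy)benzaldehyde (not isolated) | COc1cc(O[Si](C)(C)C)c(CC=C(C)C)cc1C=O | intermediate
9 | (R)-1-lithio-2-(4-methoxyphenyl)ethyl N,N-diisopropylcarbamate, as its (+)-sparteine complex (not isolated; SMILES shows the organolithium without the diamine) | COc1ccc(C[C@H](OC(=O)N(C(C)C)C(C)C)[Li])cc1 | intermediate
10 | (1RS,2S)-1-hydroxy-1-[2-methoxy-5-(3-methylbut-2-en-1-yl)-4-(trimethylsilyloxy)phenyl]-3-(4-methoxyphenyl)propan-2-yl N,N-diisopropylcarbamate (not isolated) | COc1ccc(C[C@H](OC(=O)N(C(C)C)C(C)C)C(O)c2cc(CC=C(C)C)c(O[Si](C)(C)C)cc2OC)cc1 | intermediate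
11 | (1RS,2S)-1-hydroxy-1-[4-hydroxy-2-methoxy-5-(3-methylbut-2-en-1-yl)phenyl]-3-(4-methoxyphenyl)propan-2-yl N,N-diisopropylcarbamate | COc1ccc(C[C@H](OC(=O)N(C(C)C)C(C)C)C(O)c2cc(CC=C(C)C)c(O)cc2OC)cc1 | intermediate
12 | (1RS,2S)-1-[4-hydroxy-2-methoxy-5-(3-methylbut-2-en-1-yl)phenyl]-3-(4-methoxyphenyl)propane-1,2-diol | COc1ccc(C[C@H](O)C(O)c2cc(CC=C(C)C)c(O)cc2OC)cc1 | intermediate
13 | Lespeflorin C4, (2S)-2-hydroxy-1-[4-hydroxy-2-methoxy-5-(3-methylbut-2-en-1-yl)phenyl]-3-(4-methoxyphenyl)propan-1-one | COc1ccc(C[C@H](O)C(=O)c2cc(CC=C(C)C)c(O)cc2OC)cc1 | target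

**Totals**
Total step count: 6. Longest linear sequence: 5 steps (4 → 5 → 7 → 11 → 12 → 13; steps 2 to 6).

**Three steps most likely to fail**

Risk 1, step 4 (asymmetric lithiation and addition). The one-pot sequence can suffer in three ways: residual s-BuLi may add to the aldehyde, the diamine-bound carbanion may add slowly to the ortho-methoxy aldehyde, or the er may erode. Lithiation at the benzylic CH2 instead of the O–CH2 is a further, smaller risk that this fallback does not cure. The fallback sets out from 3 and comes back at 11. The lithiated carbamate is made as before and quenched with Me3SnCl to give (R)-2-(4-methoxyphenyl)-1-(trimethylstannyl)ethyl N,N-diisopropylcarbamate F1. This stannane is isolable and configurationally stable, so its er can be measured and, if needed, raised by chiral chromatography. Tin–lithium exchange with n-BuLi in THF at −78 °C regenerates the carbanion of 9 with retention, now free of diamine and of excess base. Aldehyde 8 is then added and the mixture worked up as in step 4 to give 11. If the er of 13 is still short, 13 is recrystallised.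

Risk 2, step 5 (carbamate removal beside a free para-hydroxybenzylic alcohol). At 50 °C the carbamate may cleave incompletely, and hotter LiAlH4 can hydrogenolyse the C1–O bond through a quinone methide. The fallback sets out from 11 and comes back at 12. The phenol alone is silylated (TIPSCl, imidazole, DMF) to give (1RS,2S)-1-hydroxy-1-[2-methoxy-5-(3-methylbut-2-en-1-yl)-4-(triisopropylsilyloxy)phenyl]-3-(4-methoxyphenyl)propan-2-yl N,N-diisopropylcarbamate F2. With no phenoxide present, LiAlH4 in refluxing THF can be used safely and gives (1RS,2S)-1-[2-methoxy-5-(3-methylbut-2-en-1-yl)-4-(triisopropylsilyloxy)phenyl]-3-(4-methoxyphenyl)propane-1,2-diol F3. TBAF buffered with AcOH in THF then returns 12.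

Risk 3, step 6 (chemoselective oxidation in the presence of a free ortho-prenylphenol). DDQ may also abstract hydride from the prenyl CH2 next to the phenol, which leads to a chromene, or over-oxidise. The fallback sets out from 12 and comes back at 13. The phenol alone is acetylated (Ac2O, K2CO3, acetone, 0 °C) to give 5-[(1RS,2S)-1,2-dihydroxy-3-(4-methoxyphenyl)propyl]-4-methoxy-2-(3-methylbut-2-en-1-yl)phenyl acetate F4, which blocks every quinone-methide pathway. The benzylic carbinol is then oxidised on the surface of activated MnO2 (CH2Cl2, rt), an oxidant that does not attack allylic C–H bonds, to give 5-[(2S)-2-hydroxy-3-(4-methoxyphenyl)propanoyl]-4-methoxy-2-(3-methylbut-2-en-1-yl)phenyl acetate F5. The activated aryl acetate is removed under neutral conditions (NH4OAc, aqueous MeOH, rt) to give 13 without risk to the stereocentre.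

**Further compounds**
F1 | step 4 | (R)-2-(4-methoxyphenyl)-1-(trimethylstannyl)ethyl N,N-diisopropylcarbamate | COc1ccc(C[C@H](OC(=O)N(C(C)C)C(C)C)[Sn](C)(C)C)cc1
F2 | step 5 | (1RS,2S)-1-hydroxy-1-[2-methoxy-5-(3-methylbut-2-en-1-yl)-4-(triisopropylsilyloxy)phenyl]-3-(4-methoxyphenyl)propan-2-yl N,N-diisopropylcarbamate | COc1ccc(C[C@H](OC(=O)N(C(C)C)C(C)C)C(O)c2cc(CC=C(C)C)c(O[Si](C(C)C)(C(C)C)C(C)C)cc2OC)cc1
F3 | step 5 | (1RS,2S)-1-[2-methoxy-5-(3-methylbut-2-en-1-yl)-4-(triisopropylsilyloxy)phenyl]-3-(4-methoxyphenyl)propane-1,2-diol | COc1ccc(C[C@H](O)C(O)c2cc(CC=C(C)C)c(O[Si](C(C)C)(C(C)C)C(C)C)cc2OC)cc1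
F4 | step 6 | 5-[(1RS,2S)-1,2-dihydroxy-3-(4-methoxyphenyl)propyl]-4-methoxy-2-(3-methylbut-2-en-1-yl)phenyl acetate | COc1ccc(C[C@H](O)C(O)c2cc(CC=C(C)C)c(OC(C)=O)cc2OC)cc1
F5 | step 6 | 5-[(2S)-2-hydroxy-3-(4-methoxyphenyl)propanoyl]-4-methoxy-2-(3-methylbut-2-en-1-yl)phenyl acetate | COc1ccc(C[C@H](O)C(=O)c2cc(CC=C(C)C)c(OC(C)=O)cc2OC)cc1
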